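Retrosynthesis: the bond from the bridging CH2 to C7 of the quinone-methide half is cut first (Michael addition to an ortho-quinone methide), then the CH2–C7' bond of the aromatic half (phenolic Mannich reaction), so both halves come from one monomer, (3R,4S)-3,4,5-trimethylisochromane-6,8-diol, one portion of which is dehydrogenated at C1.
Next the C1–O2 bond of the isochromane is cut: in its benzene ring C8a (bearing C1) and C5 (bearing a methyl) both flank C4a, C8a lying para to O6 and C5 para to O8, so with C1 at the methyl level the arene is a 2,6-dimethyl-3,5-dioxygenated aryl group with a local mirror plane through C4a and C7, and either methyl can become C1 by benzylic oxidation and capture by the C3 hydroxyl.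
Last the C4–C4a bond is cut to an aryllithium and (2S,3S)-2,3-epoxybutane, and the two aryl methyls are traced back to formyl groups on 1-bromo-3,5-dimethoxybenzene.
Forward order: two formylation/reduction cycles, side-chain attachment, inversion of the carbinol, closure of the pyran ring (the only ring made), demethylation, then divergence into an oxidised and an aminomethylated monomer and their union through one formaldehyde carbon.
Stereochemistry: C4 (S) arises by SN2 inversion at the epoxide carbon and C3 (R) by Mitsunobu inversion of the (S)-carbinol; no later step breaks a bond to C3 or C4, and both halves inherit the same (3R,4S) pair.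

Key step: step 8

Assumption: (2S,3S)-2,3-epoxybutane is bought as the single enantiomer, and the quinone-methide half is written throughout as the 6-hydroxy-8-oxo tautomer of the target SMILES, which interconverts with the 8-hydroxy-6-oxo form by proton shift.

Step 1
Reactants: 1 1-bromo-3,5-dimethoxybenzene
Product: 2 2-bromo-4,6-dimethoxybenzaldehyde
Conditions: POCl3, DMF, 0 °C to 90 °C; then ice–water
Reagents that add atoms: N,N-dimethylformamide CN(C)C=O; water O
Why: Vilsmeier–Haack formylation, in which the chloroiminium electrophile attacks the position ortho to one methoxy and para to the other (between Br and OMe), electronically preferred over the position between the two methoxy groups, and the aryl iminium salt is hydrolysed to the aldehyde on work-up.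

Step 2
Reactants: 2 2-bromo-4,6-dimethoxybenzaldehyde
Product: 3 1-bromo-3,5-dimethoxy-2-methylbenzene
Conditions: Et3SiH (3 equiv), TFA, CH2Cl2, 0 °C to rt
Reagents that add atoms: none
Why: Ionic hydrogenation, in which the protonated, doubly methoxy-activated aldehyde takes hydride from the silane, the benzylic oxygen then ionises in TFA to a 2,4-dimethoxybenzyl cation that takes a second hydride, and the aryl bromide, which catalytic hydrogenolysis would endanger, is left alone.

Step 3
Reactants: 3 1-bromo-3,5-dimethoxy-2-methylbenzene
Product: 4 2-bromo-4,6-dimethoxy-3-methylbenzaldehyde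
Conditions: POCl3, DMF, 0 °C to 90 °C; then ice–water
Reagents that add atoms: N,N-dimethylformamide CN(C)C=O; water O
Why: Second Vilsmeier–Haack formylation, expected at C6 (between Br and OMe) because it is the only free position ortho to one methoxy and para to the other, while the 2-methyl group turns the neighbouring methoxy toward C4 and so shields the position between the two methoxy groups.

Step 4
Reactants: 4 2-bromo-4,6-dimethoxy-3-methylbenzaldehyde
Product: 5 3-bromo-1,5-dimethoxy-2,4-dimethylbenzene
Conditions: Et3SiH (3 equiv), TFA, CH2Cl2, 0 °C to rt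
Reagents that add atoms: none
Why: Ionic hydrogenation of the electron-rich aryl aldehyde to the methyl group by the same two hydride transfers as in step 2, which completes the symmetric 2,6-dimethyl-3,5-dimethoxyaryl bromide.

Step 5
Reactants: 5 3-bromo-1,5-dimethoxy-2,4-dimethylbenzene; 6 (2S,3S)-2,3-epoxybutane
Product: 8 (2S,3S)-3-(3,5-dimethoxy-2,6-dimethylphenyl)butan-2-ol, via aryllithium 7 (not isolated)
Conditions: n-BuLi, THF, −78 °C; then 6, BF3·OEt2, −78 °C; then H2O
Reagents that add atoms: none
Why: Bromine–lithium exchange followed by BF3-promoted SN2 opening of the epoxide by the aryllithium, where the two epoxide carbons are equivalent by C2 symmetry, attack with inversion sets the benzylic centre (future C4) as S, and the carbinol carbon keeps its S configuration, so the erythro alcohol should result.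

Step 6
Reactants: 8 (2S,3S)-3-(3,5-dimethoxy-2,6-dimethylphenyl)butan-2-ol
Product: 9 (2R,3S)-3-(3,5-dimethoxy-2,6-dimethylphenyl)butan-2-yl 4-nitrobenzoate
Conditions: 4-nitrobenzoic acid, PPh3, DIAD, THF, 0 °C to rt
Reagents that add atoms: 4-nitrobenzoic acid O=C(O)c1ccc(cc1)[N+](=O)[O-]
Why: Mitsunobu reaction, in which the alkoxyphosphonium ion is displaced by 4-nitrobenzoate (the acid of choice for hindered secondary alcohols) in an SN2 step that inverts the carbinol centre to R, giving the threo series needed for the trans-3,4-dimethylpyran.

Step 7
Reactants: 9 (2R,3S)-3-(3,5-dimethoxy-2,6-dimethylphenyl)butan-2-yl 4-nitrobenzoate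
Product: 10 (2R,3S)-3-(3,5-dimethoxy-2,6-dimethylphenyl)butan-2-ol
Conditions: K2CO3 (0.2 equiv), MeOH, rt
Reagents that add atoms: none
Why: Base-catalysed transesterification with methanol cleaves the acyl–oxygen bond only, so the R configuration just set at the carbinol carbon is retained.

Step 8
Reactants: 10 (2R,3S)-3-(3,5-dimethoxy-2,6-dimethylphenyl)butan-2-ol
Product: 12 (3R,4S)-6,8-dimethoxy-3,4,5-trimethylisochromane, via isochromenylium ion 11 (not isolated)
Conditions: DDQ (2.2 equiv), 4 Å MS, ClCH2CH2Cl (0.02 M), 0 °C to 50 °C; then Et3SiH, TFA, −20 °C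
Reagents that add atoms: none
Why: DDQ takes hydride (electron transfer from the dimethoxyarene, proton loss, second electron transfer) from one of the two equivalent methyl groups, each ortho to one methoxy and para to the other, and the C3 hydroxyl traps the resulting 2,4-dimethoxybenzyl cation to form the C1–O2 bond. The closest known reaction type is the DDQ or anodic benzylic C–H oxidation of methoxytoluenes with capture by an oxygen nucleophile, including intramolecular closure to cyclic benzylic ethers and lactones. The pyran ring closes in a 6-endo-trig mode on the exocyclic carbon of the quinoid cation (an SN1 etherification), and no stereocentre is created, C3 and C4 being carried through because no bond to either is broken. Since the first-formed isochromane loses hydride from C1 more readily than the starting methyl group does, a second equivalent of DDQ is used on purpose to carry everything to the isochromenylium ion 11, where oxidation stops because the cation and its DDQH adduct are electron-poor, and Et3SiH/TFA then returns C1 to the CH2 level so that all material converges on 12. Regioselectivity needs no control because the aryl group has a local mirror plane and closure onto either methyl gives the same 5-methylisochromane; the benzylic C4–H is spared because C4a is meta to both methoxy groups and offers no stabilised cation, and high dilution disfavors intermolecular benzylation of the free ring position.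

Step 9
Reactants: 12 (3R,4S)-6,8-dimethoxy-3,4,5-trimethylisochromane
Product: 13 (3R,4S)-3,4,5-trimethylisochromane-6,8-diol
Conditions: BBr3 (4 equiv), CH2Cl2, −78 °C to 0 °C; then H2O
Reagents that add atoms: none
Why: Aryl methyl ether cleavage by BBr3 (boron coordination, SN2 attack of bromide on the O-methyl carbon), in which any opening of the benzylic C1–O2 bond should be undone on aqueous work-up by reclosure of the hydroxyl onto C1, the C3–O bond and both stereocentres staying intact.

Step 10
Reactants: 13 (3R,4S)-3,4,5-trimethylisochromane-6,8-diol
Product: 14 (3R,4S)-6-hydroxy-3,4,5-trimethyl-3,4-dihydro-8H-isochromen-8-one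
Conditions: DDQ (1.0 equiv), 1,4-dioxane, 0 °C to rt
Reagents that add atoms: none
Why: Quinone dehydrogenation, in which DDQ abstracts hydride from C1 (activated by the ring oxygen and by the ortho and para hydroxyls) and the oxocarbenium ion loses a phenolic proton to give the neutral quinone methide, the established way from 6,8-dihydroxyisochromanes to citrinin-type chromophores.

Step 11
Reactants: 13 (3R,4S)-3,4,5-trimethylisochromane-6,8-diol
Product: 15 (3R,4S)-7-[(dimethylamino)methyl]-3,4,5-trimethylisochromane-6,8-diol
Conditions: aq. CH2O (1.05 equiv), aq. Me2NH (3 equiv), EtOH, 0 °C to rt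
Reagents that add atoms: formaldehyde C=O; dimethylamine CNC
Why: Phenolic Mannich reaction, in which the iminium ion from formaldehyde and dimethylamine attacks C7, the only unsubstituted ring position and ortho to both hydroxyls, while excess amine and low temperature should keep the product from eliminating amine prematurely.

Step 12
Reactants: 14 (3R,4S)-6-hydroxy-3,4,5-trimethyl-3,4-dihydro-8H-isochromen-8-one; 15 (3R,4S)-7-[(dimethylamino)methyl]-3,4,5-trimethylisochromane-6,8-diol
Product: 17 (3R,4S)-7-{[(3R,4S)-6,8-dihydroxy-3,4,5-trimethylisochroman-7-yl]methyl}-6-hydroxy-3,4,5-trimethyl-3,4-dihydro-8H-isochromen-8-one, via ortho-quinone methide 16 (not isolated)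
Conditions: MeCN, 60 °C, N2 sweep
Reagents that add atoms: none
Why: Mannich-base elimination to an ortho-quinone methide followed by Michael addition, in which proton transfer from the vinylogous acid 14 to the amine of 15 promotes loss of dimethylamine and C7 of 14, the central carbon of its enolised 1,3-dicarbonyl unit, adds to the exocyclic methylene with rearomatisation, as in the assembly of unsymmetrical methylene-bridged phloroglucinol dimers, no stereocentre being formed or touched.

Compound list
1 | 1-bromo-3,5-dimethoxybenzene | COc1cc(Br)cc(OC)c1 | starting material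
2 | 2-bromo-4,6-dimethoxybenzaldehyde | COc1cc(Br)c(C=O)c(OC)c1 | intermediate
3 | 1-bromo-3,5-dimethoxy-2-methylbenzene | COc1cc(Br)c(C)c(OC)c1 | intermediate
4 | 2-bromo-4,6-dimethoxy-3-methylbenzaldehyde | COc1cc(OC)c(C)c(Br)c1C=O | intermediate
5 | 3-bromo-1,5-dimethoxy-2,4-dimethylbenzene | COc1cc(OC)c(C)c(Br)c1C | intermediate
6 | (2S,3S)-2,3-epoxybutane | C[C@@H]1O[C@H]1C | starting material
7 | (3,5-dimethoxy-2,6-dimethylphenyl)lithium, formed in the flask | [Li]c1c(C)c(OC)cc(OC)c1C | intermediate
8 | (2S,3S)-3-(3,5-dimethoxy-2,6-dimethylphenyl)butan-2-ol | COc1cc(OC)c(C)c([C@H](C)[C@H](C)O)c1C | intermediate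
9 | (2R,3S)-3-(3,5-dimethoxy-2,6-dimethylphenyl)butan-2-yl 4-nitrobenzoate | COc1cc(OC)c(C)c([C@H](C)[C@@H](C)OC(=O)c2ccc(cc2)[N+](=O)[O-])c1C | intermediate
10 | (2R,3S)-3-(3,5-dimethoxy-2,6-dimethylphenyl)butan-2-ol | COc1cc(OC)c(C)c([C@H](C)[C@@H](C)O)c1C | intermediate
11 | (3R,4S)-6,8-dimethoxy-3,4,5-trimethyl-3,4-dihydroisochromenylium, ion pair with the monoanion of 2,3-dichloro-5,6-dicyanohydroquinone, formed in the flask | COc1cc(OC)c2c(c1C)[C@H](C)[C@@H](C)[O+]=C2.[O-]c1c(Cl)c(Cl)c(O)c(C#N)c1C#N | intermediate
12 | (3R,4S)-6,8-dimethoxy-3,4,5-trimethylisochromane | COc1cc(OC)c2c(c1C)[C@H](C)[C@@H](C)OC2 | intermediate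
13 | (3R,4S)-3,4,5-trimethylisochromane-6,8-diol | Cc1c(O)cc(O)c2c1[C@H](C)[C@@H](C)OC2 | intermediate
14 | (3R,4S)-6-hydroxy-3,4,5-trimethyl-3,4-dihydro-8H-isochromen-8-one | CC1=C2C(=CO[C@H](C)[C@H]2C)C(=O)C=C1O | intermediate
15 | (3R,4S)-7-[(dimethylamino)methyl]-3,4,5-trimethylisochromane-6,8-diol | Cc1c(O)c(CN(C)C)c(O)c2c1[C@H](C)[C@@H](C)OC2 | intermediate
16 | (3R,4S)-6-hydroxy-3,4,5-trimethyl-7-methylidene-3,4-dihydro-1H-isochromen-8(7H)-one, formed in the flask | C=C1C(=O)C2=C([C@H](C)[C@@H](C)OC2)C(C)=C1O | intermediate
17 | (3R,4S)-7-{[(3R,4S)-6,8-dihydroxy-3,4,5-trimethylisochroman-7-yl]methyl}-6-hydroxy-3,4,5-trimethyl-3,4-dihydro-8H-isochromen-8-one | CC1=C2C(=CO[C@H](C)[C@H]2C)C(=O)C(Cc2c(O)c(C)c3c(c2O)CO[C@H](C)[C@H]3C)=C1O | target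

Total step count: 12
Longest linear sequence: 11 steps (steps 1 to 9, then step 10 or step 11, then step 12)

Steps most likely to fail

Step 8. Hydride abstraction from the aryl methyl may be slower than intermolecular Friedel–Crafts benzylation of the free ring position or than attack on the second methyl, and the acidic silane reduction may reductively reopen the benzylic ether. The fallback is an oxa-Pictet–Spengler closure, which forms the C1–C8a bond from a formaldehyde equivalent and needs no benzylic oxidation. It sets out from 3 and comes back to the route at 12.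
- Bromine–lithium exchange of 3 (n-BuLi, THF, −78 °C) should give (3,5-dimethoxy-2-methylphenyl)lithium F1.
- F1 opens epoxide 6 under BF3·OEt2 to (2S,3S)-3-(3,5-dimethoxy-2-methylphenyl)butan-2-ol F2.
- Mitsunobu inversion with 4-nitrobenzoic acid, PPh3 and DIAD gives (2R,3S)-3-(3,5-dimethoxy-2-methylphenyl)butan-2-yl 4-nitrobenzoate F3.
- Methanolysis with K2CO3 gives (2R,3S)-3-(3,5-dimethoxy-2-methylphenyl)butan-2-ol F4.
- With dimethoxymethane and BF3·OEt2 in CH2Cl2, F4 forms 1-[(2S,3R)-3-(methoxymethoxy)butan-2-yl]-3,5-dimethoxy-2-methylbenzene F5 in the flask. Its oxocarbenium ion attacks the free ring position ortho to the side chain (para to one methoxy) and closes the pyran ring to 12.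

Step 5. Addition of the di-ortho-substituted aryllithium to the internal epoxide may be sluggish, so that BF3-induced rearrangement or halide opening of the epoxide and protonation of the aryllithium take over. The fallback reorders the route so that the epoxide is opened by the less hindered mono-ortho-methyl nucleophile and the second methyl is installed afterwards. It sets out from 3 and comes back to the route at 9.
- As above, 3 is converted through (3,5-dimethoxy-2-methylphenyl)lithium F1 and (2S,3S)-3-(3,5-dimethoxy-2-methylphenyl)butan-2-ol F2 into (2R,3S)-3-(3,5-dimethoxy-2-methylphenyl)butan-2-yl 4-nitrobenzoate F3.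
- Vilsmeier–Haack formylation (POCl3, DMF) of F3 at the free position ortho to the side chain and para to a methoxy gives (2R,3S)-3-(2-formyl-3,5-dimethoxy-6-methylphenyl)butan-2-yl 4-nitrobenzoate F6.
- Ionic hydrogenation with Et3SiH and TFA turns the formyl group into the second methyl and gives 9.

Step 12. Loss of dimethylamine may be followed by self-condensation of the quinone methide partner, or by addition of the liberated amine or of phenolic oxygen to C1 of 14, instead of carbon–carbon bond formation at C7. The fallback builds the methylene bridge between two aromatic halves first and oxidises last. It sets out from 13 and comes back to the route at 17.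
- Half an equivalent of aqueous formaldehyde under mild acid catalysis (phenol–formaldehyde condensation at the only free ring position) joins two molecules of 13 to bis[(3R,4S)-6,8-dihydroxy-3,4,5-trimethylisochroman-7-yl]methane F7.
- One equivalent of DDQ then dehydrogenates C1 of one half, as in step 10, to give 17.
- Unchanged and doubly oxidised dimer would be separated; the doubly oxidised material can be returned to F7 with NaBH4.

Further compounds
F1 | step 8 | (3,5-dimethoxy-2-methylphenyl)lithium | [Li]c1cc(OC)cc(OC)c1C
F2 | step 8 | (2S,3S)-3-(3,5-dimethoxy-2-methylphenyl)butan-2-ol | COc1cc(OC)c(C)c([C@H](C)[C@H](C)O)c1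
F3 | step 8 | (2R,3S)-3-(3,5-dimethoxy-2-methylphenyl)butan-2-yl 4-nitrobenzoate | COc1cc(OC)c(C)c([C@H](C)[C@@H](C)OC(=O)c2ccc(cc2)[N+](=O)[O-])c1
F4 | step 8 | (2R,3S)-3-(3,5-dimethoxy-2-methylphenyl)butan-2-ol | COc1cc(OC)c(C)c([C@H](C)[C@@H](C)O)c1
F5 | step 8 | 1-[(2S,3R)-3-(methoxymethoxy)butan-2-yl]-3,5-dimethoxy-2-methylbenzene | COc1cc(OC)c(C)c([C@H](C)[C@@H](C)OCOC)c1
F6 | step 5 | (2R,3S)-3-(2-formyl-3,5-dimethoxy-6-methylphenyl)butan-2-yl 4-nitrobenzoate | COc1cc(OC)c(C)c([C@H](C)[C@@H](C)OC(=O)c2ccc(cc2)[N+](=O)[O-])c1C=O
F7 | step 12 | bis[(3R,4S)-6,8-dihydroxy-3,4,5-trimethylisochroman-7-yl]methane | Cc1c(O)c(Cc2c(O)c(C)c3c(c2O)CO[C@H](C)[C@H]3C)c(O)c2c1[C@H](C)[C@@H](C)OC2
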